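**Retrosynthetic overview**
1. The C22 end of the chain comes from 1-docosanol 1, oxidised to docosanal 2; the carboxyl end comes from methyl 15-bromopentadecanoate 3.
2. Key disconnection, C15–C16 of the acyl chain: the carbonyl carbon of 2, as its N–H hydrazone 4, acts as a primary alkyl carbanion equivalent and is joined to the CH2Br carbon of 3 with loss of N2. This gives methyl heptatriacontanoate 5 with no functional group left at the junction.
3. Last disconnection, the ester C–O bond: 5 and tyrosol 6 give the target 7 by lipase transesterification at the primary alcohol only, so the phenol is never protected.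
4. No ring is formed (the benzene ring is bought in 6) and there is no stereocentre to set.

Assumption: the acyl chain of the SMILES is read as 37 carbons (heptatriacontanoyl); the molecule has no stereocentre or stereogenic double bond, so it is achiral and is made as the single compound drawn.

**Step 1**
Reactants: 1 1-docosanol
Product: 2 docosanal
Conditions: TEMPO (10 mol %), PhI(OAc)2 (1.1 equiv), CH2Cl2, 35 °C
Reagents that add atoms: none
Why: Oxoammonium-mediated alcohol oxidation (TEMPO/PhI(OAc)2) stops at the aldehyde under anhydrous conditions because no aldehyde hydrate forms, and the saturated chain offers nothing else to oxidise; no stereocentre is involved.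

**Step 2**
Reactants: 2 docosanal (1.5 equiv); 3 methyl 15-bromopentadecanoate
Product: 5 methyl heptatriacontanoate, via docosanal hydrazone 4 (not isolated)
Conditions: N2H4·H2O (1.2 equiv per 2), THF, rt, 1 h, then 4 Å MS; then 3, Ni(cod)2 (10 mol %), PMe3 (20 mol %), K3PO4 (2 equiv), THF, 60 °C, 16 h
Reagents that add atoms: none
Why: Proposed new method: condensation gives the N–H hydrazone 4, whose carbon behaves as a primary alkyl carbanion equivalent (Wolff–Kishner-type reversal of the aldehyde carbon's polarity); zerovalent nickel adds oxidatively to the primary C–Br bond of 3, the hydrazone binds through nitrogen and is deprotonated by K3PO4, loss of N2 leaves a dialkylnickel species and reductive elimination forms the C15–C16 bond between two carbons that are both electrophilic in their parent forms; the closest known reaction type is the nickel-catalysed denitrogenative C(sp3)–C(sp3) coupling of aryl aldehyde N–H hydrazones with unactivated primary alkyl halides, extended here to an aliphatic hydrazone, with the methyl ester inert to the weak base and no stereocentre formed.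

**Step 3**
Reactants: 5 methyl heptatriacontanoate; 6 tyrosol, 2-(4-hydroxyphenyl)ethanol
Product: 7 2-(4-hydroxyphenyl)ethyl heptatriacontanoate (target)
Conditions: immobilised Candida antarctica lipase B, 6 (3 equiv), toluene/2-methyl-2-butanol 1:1, 70 °C, 4 Å MS
Reagents that add atoms: none
Why: Lipase-catalysed transesterification through an acyl-enzyme acylates only the primary aliphatic hydroxyl of tyrosol, because phenols are not acyl acceptors for this enzyme, and trapping of methanol on the sieves drives the equilibrium; no stereocentre is involved.

**Compound list**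
1 | 1-docosanol | CCCCCCCCCCCCCCCCCCCCCCO | starting material
2 | docosanal | CCCCCCCCCCCCCCCCCCCCCC=O | intermediate
3 | methyl 15-bromopentadecanoate | BrCCCCCCCCCCCCCCC(=O)OC | starting material
4 | docosanal hydrazone (E) | CCCCCCCCCCCCCCCCCCCCC/C=N/N | intermediate
5 | methyl heptatriacontanoate | CCCCCCCCCCCCCCCCCCCCCCCCCCCCCCCCCCCCC(=O)OC | intermediate
6 | tyrosol, 2-(4-hydroxyphenyl)ethanol | OCCc1ccc(O)cc1 | starting material
7 | 2-(4-hydroxyphenyl)ethyl heptatriacontanoate | CCCCCCCCCCCCCCCCCCCCCCCCCCCCCCCCCCCCC(=O)OCCc1ccc(O)cc1 | target

**Totals**
Total step count: 3. Longest linear sequence: 3 steps (1 → 2 → 5 → 7).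

**Steps most likely to fail, most risky first**

Step 2. An aliphatic N–H hydrazone is less acidic and less prone to denitrogenative metalation than a benzylic one. Competing paths are Wolff–Kishner reduction of 4 to docosane, azine formation, N-alkylation of 4 by 3, and β-hydride elimination from the alkylnickel derived from 3. The fallback keeps the same aldehyde carbon as the nucleophile but uses it as an acyl anion equivalent. It sets out from 2 and 3 and comes back to the route at 7. Compound 2 is condensed with propane-1,3-dithiol (BF3·OEt2, CH2Cl2) to give 2-henicosyl-1,3-dithiane F1. Compound 3 is hydrolysed with aqueous HBr in AcOH to 15-bromopentadecanoic acid F2. F1 is lithiated (n-BuLi, THF, −30 °C) and alkylated with the lithium salt of F2 (made with LiN(SiMe3)2; THF/DMPU, −30 °C to rt) to give 15-(2-henicosyl-1,3-dithian-2-yl)pentadecanoic acid F3. Raney Ni in refluxing EtOH/THF desulfurises F3 to heptatriacontanoic acid F4. F4 is esterified with 6 (p-TsOH, toluene, Dean–Stark; the phenol does not esterify under Fischer conditions) to reach 7.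

Step 3. A C37 acyl chain may be a slow substrate for the lipase, and the ester is poorly soluble. The fallback replaces enzymatic chemoselectivity by a protecting group. It sets out from 6 (and uses 5) and comes back at 7. Compound 6 is benzylated at the phenol only (BnBr, K2CO3, acetone, reflux) to 2-[4-(benzyloxy)phenyl]ethanol F5. F5 and 5 are transesterified with Ti(OiPr)4 (5 mol %) in toluene at 110 °C with distillation of methanol to give 2-[4-(benzyloxy)phenyl]ethyl heptatriacontanoate F6. Hydrogenolysis (H2, Pd/C, THF/EtOAc, 40 °C) removes the benzyl group to give 7.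

Step 1. The waxy alcohol is poorly soluble and the long-chain aldehyde can go on to the acid or to the wax ester docosyl docosanoate. The fallback replaces direct oxidation by activation and displacement with DMSO. It sets out from 1 and comes back at 2. Compound 1 is tosylated (TsCl, pyridine, CH2Cl2) to docosyl 4-methylbenzenesulfonate F7, which undergoes Kornblum oxidation (DMSO, NaHCO3, 150 °C) to 2.

**Further compounds**
F1 | step 2 | 2-henicosyl-1,3-dithiane | CCCCCCCCCCCCCCCCCCCCCC1SCCCS1
F2 | step 2 | 15-bromopentadecanoic acid | BrCCCCCCCCCCCCCCC(=O)O
F3 | step 2 | 15-(2-henicosyl-1,3-dithian-2-yl)pentadecanoic acid | CCCCCCCCCCCCCCCCCCCCCC1(CCCCCCCCCCCCCCC(=O)O)SCCCS1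
F4 | step 2 | heptatriacontanoic acid | CCCCCCCCCCCCCCCCCCCCCCCCCCCCCCCCCCCCC(=O)O
F5 | step 3 | 2-[4-(benzyloxy)phenyl]ethanol | OCCc1ccc(OCc2ccccc2)cc1
F6 | step 3 | 2-[4-(benzyloxy)phenyl]ethyl heptatriacontanoate | CCCCCCCCCCCCCCCCCCCCCCCCCCCCCCCCCCCCC(=O)OCCc1ccc(OCc2ccccc2)cc1
F7 | step 1 | docosyl 4-methylbenzenesulfonate | CCCCCCCCCCCCCCCCCCCCCCOS(=O)(=O)c1ccc(C)cc1
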